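**Assumptions (one line each).** The target is the (2S)-flavanone. I read the SMILES as the same configuration as (S)-naringenin, and the CIP order is O > aryl > CH2 > H. I also assume recombinant chalcone isomerase (CHI) accepts the 3'-OMe/5'-prenyl B-ring.

## Retrosynthesis
- Target **1** comes from chalcone **2** by a stereospecific intramolecular oxa-Michael addition, which closes ring C last and sets C2 (S).
- Chalcone **2** comes from Claisen–Schmidt condensation of 5-prenylvanillin **3** with phloroacetophenone **4**.
- Aldehyde **3** comes from cross-metathesis of 5-allylvanillin **5** with 2-methyl-2-butene **6**.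
- **5** comes from aromatic Claisen rearrangement of allyl ether **7**, which is made from vanillin **8** and allyl bromide **9**. The Claisen/metathesis sequence is used because a direct Claisen of a prenyl ether would give the reverse-prenyl product.

## Route

**Step 1**
Reactants: **8** vanillin; **9** allyl bromide
Product: **7** 4-allyloxy-3-methoxybenzaldehyde
Conditions: K2CO3, DMF, rt, 12 h
Reagents that add atoms: allyl bromide, C=CCBr
Why: Williamson O-alkylation of the only phenol; the aldehyde is untouched.

**Step 2**
Reactants: **7**
Product: **5** 3-allyl-4-hydroxy-5-methoxybenzaldehyde (5-allylvanillin)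
Conditions: neat, 200 °C, 2 h (or N,N-diethylaniline, reflux)
Reagents that add atoms: none
Why: aromatic Claisen [3,3] rearrangement; C3 is blocked by OMe, so the allyl group goes to C5 and the product is the free phenol.

**Step 3**
Reactants: **5**; **6** 2-methyl-2-butene
Product: **3** 4-hydroxy-3-methoxy-5-(3-methylbut-2-enyl)benzaldehyde (5-prenylvanillin)
Conditions: Grubbs II (5 mol%), 2-methyl-2-butene (20 equiv), CH2Cl2, 40 °C, sealed tube, 16 h
Reagents that add atoms: 2-methyl-2-butene, CC=C(C)C
Why: olefin cross-metathesis. The terminal allyl alkene exchanges with the trisubstituted alkene to give the normal prenyl group and propene; the aldehyde and phenol are tolerated.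

**Step 4**
Reactants: **3**; **4** 2',4',6'-trihydroxyacetophenone
Product: **2** (E)-chalcone, 1-(2,4,6-trihydroxyphenyl)-3-[4-hydroxy-3-methoxy-5-(3-methylbut-2-enyl)phenyl]prop-2-en-1-one
Conditions: KOH (about 10 equiv), EtOH/H2O, N2, 50 °C, 48 h; then 1 M HCl to pH 4 at 0 °C; silica chromatography
Reagents that add atoms: none (KOH and HCl leave no atoms in the product; H2O is lost)
Why: Claisen–Schmidt (base-mediated aldol condensation). The fully deprotonated polyphenolate gives the E-chalcone and resists cyclisation in strong base, so no protecting groups are needed.

**Step 5**
Reactants: **2**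
Product: **1** (2S)-5,7,4'-trihydroxy-3'-methoxy-5'-prenylflavanone (target)
Conditions: recombinant chalcone isomerase (Medicago sativa CHI), 50 mM phosphate buffer pH 7.0, 5% DMSO, 25 °C, 1–2 h; extract with EtOAc
Reagents that add atoms: none (isomerisation)
Why: enzymatic 6-endo oxa-Michael cyclisation of the 6'-hydroxychalcone, which delivers the (2S)-flavanone exclusively. Mild, near-neutral conditions avoid the base-mediated ring-opening that would racemise C2.

## Checks
- **Target match:** the flavanone ring is 6-membered, with 5,7-OH on ring A and a 4'-OH, 3'-OMe and 5'-prenyl on ring B. The formula is C21H22O6, and chalcone **2** is an isomer of it. Compound **3** (C13H16O3) plus **4** (C8H8O4) minus H2O gives **2** (C21H22O6).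
- **Functional groups:** the prenyl alkene sees no strong acid at any point. Steps 1–3 involve no chemistry that touches the ketone or phenols of ring A. The free phenols survive steps 2–5, and N2 is used in step 4 against phenolate oxidation.
- **Stereochemistry:** the only stereocentre (C2) is created in the last step under near-neutral conditions, so it is not scrambled afterwards. Chalcone **2** is checked by chiral HPLC for contamination with racemic flavanone before step 5.

## Compound list
1 | (2S)-5,7-dihydroxy-2-(4-hydroxy-3-methoxy-5-prenylphenyl)chroman-4-one | COc1cc([C@@H]2CC(=O)c3c(O)cc(O)cc3O2)cc(CC=C(C)C)c1O | target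
2 | (E)-2',4',6',4-tetrahydroxy-3-methoxy-5-prenylchalcone | COc1cc(/C=C/C(=O)c2c(O)cc(O)cc2O)cc(CC=C(C)C)c1O | intermediate
3 | 4-hydroxy-3-methoxy-5-prenylbenzaldehyde | COc1cc(C=O)cc(CC=C(C)C)c1O | intermediate
4 | 2',4',6'-trihydroxyacetophenone (phloroacetophenone) | CC(=O)c1c(O)cc(O)cc1O | starting material
5 | 3-allyl-4-hydroxy-5-methoxybenzaldehyde | COc1cc(C=O)cc(CC=C)c1O | intermediate
6 | 2-methyl-2-butene | CC=C(C)C | starting material (reagent)
7 | 4-allyloxy-3-methoxybenzaldehyde | COc1cc(C=O)ccc1OCC=C | intermediate
8 | vanillin | COc1cc(C=O)ccc1O | starting material
9 | allyl bromide | C=CCBr | starting material (reagent)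

**Total steps:** 5. **Longest linear sequence:** 5 steps (vanillin → 7 → 5 → 3 → 2 → 1). Phloroacetophenone joins convergently at step 4.

## Three steps most likely to fail
1. **Step 5 (CHI cyclisation).** The enzyme may not accept the 3'-OMe/5'-prenyl B-ring, or the background racemic cyclisation may compete.
   - Fallback: cyclise **2** non-enzymatically (NaOAc, EtOH, reflux) to racemic **1**, then isolate the (S)-enantiomer by preparative chiral HPLC (polysaccharide column).
2. **Step 4 (unprotected Claisen–Schmidt).** The 4-phenoxide aldehyde is a poor electrophile, so yields may be low and oxidation products may form.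
   - Fallback: protect the phenols of **4** and of the aldehyde as MOM ethers, condense, and remove the MOM groups under mild acid (e.g. PPTS, MeOH, 40 °C) that the prenyl alkene tolerates.
3. **Step 3 (cross-metathesis on the free phenol).** Ru–H isomerisation to the propenyl arene or homodimerisation may compete.
   - Fallback: make **3** by Stille coupling of commercial 5-bromovanillin with prenyltributylstannane (Pd(PPh3)4, toluene, 100 °C), which avoids the allyl/metathesis route entirely.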